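## The problem

Target 21 is a trans-fused bicyclo[5.3.0]decane. The numbering used throughout is: five-membered ring C1–C5, seven-membered ring C1, C5–C10; C1 carries the angular methyl, C2 the acetate, C4 the isopropyl carbinol, C5 the fusion hydrogen, C6 the veratrate, C8 (methyl) and C9 the epoxide; β is the face of the C1 methyl. Seven stereocentres (1S,2S,4S,5R,6S,8R,9S) sit on ten ring carbons; C1 is quaternary and the C5 hydrogen is α, trans to the methyl. All four oxygen functions (C2, C4, C6, epoxide) lie on the β-face. Once C1 and the trans fusion exist, attack anti to the angular methyl gives the right result at C4 and C6, whereas C2 (next to C1) and C8/C9 need delivery from an oxygen already in place. C1 therefore has to be set first and absolutely, C5 has to be fixed before C4 stops being a carbonyl, and the 4β- and 6β-hydroxyls then serve as internal directors. The sensitive elements are the trisubstituted epoxide (acid), two different esters on secondary alcohols beside a free tertiary alcohol (order of acylation, migration), β-oxygenated ketones on the way (dehydration, retro-aldol) and skipped alkenes that can move into conjugation. The enabling feature is that C1 is β to both C4 and C6 through C5. With carbonyls at C4 and C6, a C1=C5 double bond inside the seven-membered ring and a two-carbon vinyl unit C2=C3 on C4, the skeleton is a 2-acyl divinyl ketone whose 4π closure forms C1–C2, the five-membered ring and the quaternary centre at once.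

## Retrosynthesis

**21 ⇒ 19 + 20; 19 ⇒ 18; 18 ⇒ 17.** The cuts are the C6–O acyl bond (to acid chloride 20), the two epoxide C–O bonds, and the O–Si bond at C6. The veratrate goes on last because the free 6β-hydroxyl of 18 is the only group placed to carry an oxidant to the β-face of C8=C9. Putting the acetate on last instead would leave two secondary alcohols to tell apart. Alkene 18 has two stereocentres fewer and no acid-labile group; 17 differs from it only by the silyl ether that keeps C6 apart from C2. The forward steps must cleave the silyl ether without touching the acetate, deliver oxygen syn to O6, and acylate a hindered secondary alcohol beside a tertiary one.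

**17 ⇒ 16 ⇒ 13.** The cuts are the acetyl C–O bond and then the C2–O bond, traced back through a C2–Si bond to the C2=C3 alkene of 13. Conjugate addition of an oxygen equivalent to the enone of 12 would be simpler to plan, but an external reagent reaches C2 anti to the neighbouring angular methyl and would give 2α. A C2 ketone plus hydride would give 2β but costs an oxidation and a reduction. A silicon hydride tethered to the 4β-oxygen can reach C2 only on the β-face. Compound 13 has one oxygen and one stereocentre fewer. The forward reaction must be a 5-endo hydrosilylation cis to O4 followed by C–Si oxidation with retention.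

**13 ⇒ 12.** The cut is the C4–isopropyl bond. Earlier, in 10, C5 is trigonal and the ring offers no facial bias; later is not possible because C5 stays epimerisable as long as C4 is a ketone. In 12 the C6 branch on C5 and the 1,3-related methyl both close the β-face. The forward reaction must be a 1,2-addition of a secondary alkyl nucleophile to a hindered, enolisable enone without enolisation.

**12 ⇒ 11 ⇒ 10.** The cuts are O–Si, then the C6–H and C5–H bonds; ketol 11 is the mono-reduction product of the enolised diketone 10. Telling the two carbonyls apart by O-alkylation would give two regioisomeric enol ethers and leave the ring flat. Reduction through the diketo tautomer uses the intrinsic difference (C6 isolated, C4 cross-conjugated) and sets C5 and C6 in one event. Compound 10 has a single stereocentre. The forward reaction must reduce one carbonyl only, avoid dehydration, and give the trans fusion.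

**10 ⇒ 9 (key cut).** The cut is C1–C2. It removes the five-membered ring and the only stereocentre and leaves an achiral monocyclic trienedione; the competing ring cuts are weighed under "Roads not taken". The C2 terminus of 9 carries a trimethylsilyl group. A bare acryloyl unit would form the same bond, but it is a weak nucleophilic terminus and polymerises readily. Silicon makes C2 the nucleophilic carbon, stabilises the cation after closure and is lost in the step, so 10 is the same either way. The forward reaction must select one sense of conrotation.

**9 ⇒ 5 + 8 + CO; 8 ⇒ 6 + 7.** The cuts are both C–C bonds at the C4 carbonyl. Metallating the bromo enone and acylating it is not possible beside the ketone, so the carbonyl is brought in as CO between the alkenyl bromide 5 and the alkenyl stannane 8. Stannane 8 comes in one step from alkyne 6 and tin hydride 7.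

**5 ⇒ 4 ⇒ 2 + 3; 2 ⇒ 1.** The cut is the one-carbon ring expansion: the CBr carbon of 5 (later C5) is inserted as dibromocarbene from 3 into the enol ether double bond of diene 2. Arene 1 already has every carbon in place: its methoxy carbon becomes C6, its two methyl-bearing carbons become C1 and C8. The forward steps must add the carbene to the enol ether only and open the ring without moving the skipped diene.

## Roads not taken

**Alternative 1: oxidative coupling of two ketone enolates.** The cut is C7–C8, so the seven-membered ring is closed last on a finished cyclopentane. The diketone A1 (C6 methyl ketone on C5, C9 ethyl ketone on the C10 arm of C1) would be turned into its bis-enolate and oxidised with a divalent copper salt to the cyclic 1,4-diketone A2.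
- Merits: C1, C2, C4 and C5 are fixed before any bicycle exists, the fusion hydrogen never sits next to an enolised diketone, and both enolisations are regiochemically clean (methyl versus tertiary C5; ethyl side versus neopentyl C10).
- Weak points: an oxidative hetero-coupling has to close a seven-membered ring against oligomerisation and homo-coupling. The C9 carbonyl of A2 must afterwards be converted into the C8=C9 alkene before the epoxide can be made. A1 itself, a cyclopentane with a quaternary carbon, three further stereocentres and two different ketone chains, needs a long synthesis before the key step can be tried.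
- Comparison: in stereochemical security at C2, C4 and C5 this road is the better one. The chosen plan sets against it a ring closure of a favourable size, both rings and the quaternary centre after six steps from an anisole, and catalytic absolute control.

**Alternative 2: intramolecular Buchner reaction.** The cuts are C1–C5 and C1–C10. A rhodium carbenoid generated at C1 of the diazo ketone A3 would add to the C5–C10 bond of its 2-methoxy-4-methylphenyl ring, and the norcaradiene would open to the cycloheptatriene ketone A4.
- Merits: one step gives both rings and the quaternary centre from an arene that already carries the C6 oxygen and the C8 methyl. C2 arrives as a ketone, which hydride should reduce anti to the methyl to the 2β-alcohol without any tether. C4 is a defined tertiary carbinol from the start.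
- Weak points: the carbenoid carbon bears a methyl group, so 1,2-hydride shift to an enone competes. The arene offers two ortho bonds and C–H insertion as further outlets. C1 is set only by 1,3-induction from C4. A4 still has a trigonal C5 and three ring alkenes, two of which must be reduced selectively.
- Comparison: this road is equal in directness and better at C2 and C4. The chosen plan sets against it a catalyst-controlled C1, no β-hydrogen problem at the reactive centre, and a product (10) whose seven-membered ring already has only the C8=C9 alkene that the target needs.

**Alternative 3: photochemical Wolff contraction of a p-menthane ketone.** Irradiation of the 2-diazocyclohexanone A5 in an alcohol would expel nitrogen, C4 would migrate from C6 to C5 with retention, and the ketene would be trapped as the cyclopentane ester A6.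
- Merits: absolute configuration comes from the chiral pool, and C1, C2 and C4 are arranged on a conformationally well-understood six-membered ring. The allylsilane arm of A6 is placed for a later closure onto C6 that would deliver the C8=C9 alkene.
- Weak points: the key step makes no ring of the target's seven-membered half, so a second, medium-ring closure is still owed. C5 is set by ketene protonation and stays epimerisable next to the ester. The carbene can add to the pendant alkene instead of rearranging. A5, with a quaternary centre, an allylsilane stereocentre and two protected alcohols, needs a long linear sequence.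
- Comparison: this road is better in that it needs no asymmetric catalysis and settles C2 and C4 early. The chosen plan sets against it a much shorter route to the complete ring system.

Key step: step 6

Assumption: the sense of induction of the two chiral catalysts ((S,S)-t-Bu-box in step 6, (S,S)-TsDPEN in step 7) is taken from the usual models for these catalysts; if either proves opposite, the mirror-image ligand is used.

## Route

Step 1
Reactants: 1 2,5-dimethylanisole
Product: 2 1-methoxy-2,5-dimethylcyclohexa-1,4-diene
Conditions: Li, NH3 (l), t-BuOH, THF, −78 to −33 °C; MeOH quench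
Reagents that add atoms: none
Why: Birch reduction: the arene takes up two electrons and two protons so that the methoxy and both methyl groups stay on the remaining double bonds, giving the skipped diene with the enol ether intact. The non-acidic quench keeps the diene from moving into conjugation and the enol ether from hydrolysing.

Step 2
Reactants: 2 1-methoxy-2,5-dimethylcyclohexa-1,4-diene; 3 bromoform
Product: 4 7,7-dibromo-1-methoxy-3,6-dimethylbicyclo[4.1.0]hept-3-ene (racemic, cis-fused)
Conditions: KOt-Bu, pentane, −20 to 0 °C
Reagents that add atoms: none
Why: Dibromocarbene generated by α-elimination is electrophilic and should add to the most electron-rich alkene, the tetrasubstituted enol ether, in preference to the trisubstituted ring alkene. The [2+1] addition is cis by necessity, so one racemic diastereomer is expected.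

Step 3
Reactants: 4 7,7-dibromo-1-methoxy-3,6-dimethylbicyclo[4.1.0]hept-3-ene
Product: 5 2-bromo-3,6-dimethylcyclohepta-2,5-dien-1-one
Conditions: AgNO3, CaCO3, acetone/H2O, rt, dark
Reagents that add atoms: water, O
Why: Silver-assisted loss of the endo bromide triggers disrotatory opening of the cyclopropane to an allyl cation held as an oxocarbenium ion; water adds and methanol leaves (gem-dihalocyclopropane ring expansion to a 2-bromo enone). CaCO3 takes up the acid so that the skipped diene should stay in place.

Step 4
Reactants: 6 ethynyltrimethylsilane; 7 tributyltin hydride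
Product: 8 (E)-trimethyl[2-(tributylstannyl)ethenyl]silane
Conditions: AIBN (cat.), neat, 85 °C
Reagents that add atoms: none
Why: Radical hydrostannylation of a silylalkyne: the stannyl radical adds to the terminal carbon, and reversible radical addition equilibrates the product to the (E)-1,2-disubstituted alkene.

Step 5
Reactants: 5 2-bromo-3,6-dimethylcyclohepta-2,5-dien-1-one; 8 (E)-trimethyl[2-(tributylstannyl)ethenyl]silane
Product: 9 3,6-dimethyl-2-[(2E)-3-(trimethylsilyl)prop-2-enoyl]cyclohepta-2,5-dien-1-one
Conditions: Pd(PPh3)4 (5 mol%), CO (3 atm), THF, 55 °C, BHT (trace)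
Reagents that add atoms: carbon monoxide, [C-]#[O+]
Why: Carbonylative Stille coupling: the α-bromo enone adds oxidatively to zerovalent palladium, CO inserts, the alkenyl group is transferred from tin (tin before silicon, E geometry retained) and reductive elimination gives the divinyl ketone. CO pressure should suppress direct coupling, and the β-silyl group makes the product far less prone to polymerise than a bare acryloyl ketone.

Step 6
Reactants: 9 3,6-dimethyl-2-[(2E)-3-(trimethylsilyl)prop-2-enoyl]cyclohepta-2,5-dien-1-one
Product: 10 (3aR)-8-hydroxy-3a,6-dimethyl-4,7-dihydroazulen-1(3aH)-one (C6 enol of the C4,C6-dione; (1R) in route numbering)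
Conditions: Cu(OTf)2 (10 mol%), (S,S)-t-Bu-box (11 mol%), (CF3)2CHOH (1.5 equiv), CH2Cl2, 0 °C to rt
Reagents that add atoms: none
Why: The C4 and C6 carbonyls of 9 bind the divalent copper–bis(oxazoline) complex as a chelate, which holds the C1=C5–C4(O)–C3=C2 unit in the U shape and turns it into a pentadienyl cation. Thermal conrotatory 4π electrocyclisation then joins the methyl-bearing C1 to the silyl-bearing C2; this is the mode by which the five-membered ring closes, and it leaves a copper-bound oxyallyl cation whose charge at C3 is β to silicon. Loss of the silyl group to hexafluoroisopropanol places the double bond at C2=C3, the only position open because C1 and C5 carry no hydrogen, and 10 is released as the enol. The closest known reactions are the enantioselective Nazarov cyclisation of 2-acyl and 2-alkoxycarbonyl divinyl ketones with Cu(OTf)2 and a bis(oxazoline), and the silicon-directed Nazarov cyclisation of β-silyl divinyl ketones. The only new stereocentre is the quaternary C1; it is decided by the sense of conrotation, which the C2-symmetric ligand on the chelated metal should select by blocking one rotation of the C1 terminus. C5 stays trigonal in the enol, so no ring-fusion isomer can arise here. The step needs torquoselectivity and must outrun γ-deprotonation at C10 or C7; two-point binding, β-silicon stabilisation and low temperature are meant to secure both.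

Step 7
Reactants: 10 (3aR)-8-hydroxy-3a,6-dimethyl-4,7-dihydroazulen-1(3aH)-one
Product: 11 (3aR,8S,8aR)-8-hydroxy-3a,6-dimethyl-4,7,8,8a-tetrahydroazulen-1(3aH)-one (6β-hydroxy-1β,8-dimethyl-5αH-bicyclo[5.3.0]deca-2,8-dien-4-one)
Conditions: RuCl(p-cymene)[(S,S)-TsDPEN] (2 mol%), HCO2H/Et3N (5:2), CH2Cl2, 0 °C to rt
Reagents that add atoms: none
Why: Noyori–Ikariya transfer hydrogenation with dynamic kinetic resolution, a known way to reduce one carbonyl of a 2-substituted 1,3-diketone: hydride goes to the diketo tautomer, where the isolated C6 carbonyl should react ahead of the cross-conjugated C4 carbonyl. In the trans-fused tautomer (5α-H) the β-face of C6 is screened by the 1,3-related angular methyl, so substrate and catalyst should both favour α-attack, giving the 6β (6S) alcohol. Fast keto–enol exchange should funnel the material through this tautomer and so fix 5α-H.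

Step 8
Reactants: 11 6β-hydroxy-1β,8-dimethyl-5αH-bicyclo[5.3.0]deca-2,8-dien-4-one
Product: 12 6β-(tert-butyldimethylsilyloxy)-1β,8-dimethyl-5αH-bicyclo[5.3.0]deca-2,8-dien-4-one
Conditions: TBSOTf, 2,6-lutidine, CH2Cl2, −78 °C
Reagents that add atoms: tert-butyldimethylsilyl triflate, CC(C)(C)[Si](C)(C)OS(=O)(=O)C(F)(F)F
Why: Silylation of the secondary alcohol with a silyl triflate and a hindered base at low temperature should be faster than enolisation of the ketone, so C5 keeps its configuration. The silyl ether also blocks retro-aldol cleavage and dehydration of the ketol.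

Step 9
Reactants: 12 6β-(tert-butyldimethylsilyloxy)-1β,8-dimethyl-5αH-bicyclo[5.3.0]deca-2,8-dien-4-one
Product: 13 6β-(tert-butyldimethylsilyloxy)-4α-isopropyl-1β,8-dimethyl-5αH-bicyclo[5.3.0]deca-2,8-dien-4β-ol
Conditions: i-PrMgCl, CeCl3 (anhydrous), THF, −78 °C
Reagents that add atoms: isopropylmagnesium chloride, CC(C)[Mg]Cl
Why: Organocerium 1,2-addition to an enone: the weakly basic reagent should add to the C4 carbonyl without enolising C5 or adding in 1,4 fashion. The β-face of C4 is closed by the C6 branch on C5 and by the 1,3-related angular methyl, so isopropyl should enter from the α-face and leave the tertiary hydroxyl β.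

Step 10
Reactants: 13 6β-(tert-butyldimethylsilyloxy)-4α-isopropyl-1β,8-dimethyl-5αH-bicyclo[5.3.0]deca-2,8-dien-4β-ol
Product: 16 6β-(tert-butyldimethylsilyloxy)-4α-isopropyl-1β,8-dimethyl-5αH-bicyclo[5.3.0]dec-8-ene-2β,4β-diol, via dimethylsilyl ether 14 (not isolated), via bridged cyclic siloxane 15 (not isolated)
Conditions: ClSiMe2H, Et3N, DMAP (cat.), CH2Cl2, 0 °C; Pt2[(CH2=CHSiMe2)2O]3 (1 mol%), toluene, 60 °C; 30% H2O2, KF, KHCO3, THF/MeOH, 40 °C
Reagents that add atoms: chlorodimethylsilane, C[SiH](C)Cl (its silicon stays only in 14 and 15); hydrogen peroxide, OO
Why: Tethered hydrosilylation of an allylic alcohol followed by Tamao–Fleming oxidation: the Si–H bound to the 4β-oxygen can reach only C2 (5-endo; C3 would need a four-membered ring) and only on the β-face, giving 15 with silicon cis to O4. Oxidation of the C–Si bond proceeds with retention, so the new hydroxyl should be 2β, cis to the angular methyl, the face an external reagent would avoid. The trisubstituted C8=C9 alkene and the silyl ether should not react under these conditions.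

Step 11
Reactants: 16 6β-(tert-butyldimethylsilyloxy)-4α-isopropyl-1β,8-dimethyl-5αH-bicyclo[5.3.0]dec-8-ene-2β,4β-diol
Product: 17 2β-acetoxy-6β-(tert-butyldimethylsilyloxy)-4α-isopropyl-1β,8-dimethyl-5αH-bicyclo[5.3.0]dec-8-en-4β-ol
Conditions: Ac2O, pyridine, DMAP (cat.), CH2Cl2, 0 °C to rt
Reagents that add atoms: acetic anhydride, CC(=O)OC(C)=O
Why: DMAP-catalysed acetylation should distinguish the secondary 2β-hydroxyl from the tertiary 4β-hydroxyl by rate. C6 is still silylated, so only one ester can form.

Step 12
Reactants: 17 2β-acetoxy-6β-(tert-butyldimethylsilyloxy)-4α-isopropyl-1β,8-dimethyl-5αH-bicyclo[5.3.0]dec-8-en-4β-ol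
Product: 18 2β-acetoxy-4α-isopropyl-1β,8-dimethyl-5αH-bicyclo[5.3.0]dec-8-ene-4β,6β-diol
Conditions: HF·pyridine, pyridine, THF, 0 °C to rt
Reagents that add atoms: none
Why: Fluoride cleavage of the silyl ether under buffered, non-basic conditions, so the acetate should neither hydrolyse nor migrate. The tertiary alcohol and the trisubstituted alkene should tolerate the medium.

Step 13
Reactants: 18 2β-acetoxy-4α-isopropyl-1β,8-dimethyl-5αH-bicyclo[5.3.0]dec-8-ene-4β,6β-diol
Product: 19 2β-acetoxy-8β,9β-epoxy-4α-isopropyl-1β,8α-dimethyl-5αH-bicyclo[5.3.0]decane-4β,6β-diol
Conditions: VO(acac)2 (5 mol%), t-BuOOH (decane), CH2Cl2, 0 °C to rt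
Reagents that add atoms: tert-butyl hydroperoxide, CC(C)(C)OO
Why: Vanadium-catalysed hydroxyl-directed epoxidation of a homoallylic alcohol: the 6β-alkoxide binds the vanadium peroxide and should deliver oxygen to the same face of C8=C9, giving the 8β,9β-epoxide. This is the face an undirected peracid would avoid because of the angular methyl, and no other alkene is left in 18.

Step 14
Reactants: 19 2β-acetoxy-8β,9β-epoxy-4α-isopropyl-1β,8α-dimethyl-5αH-bicyclo[5.3.0]decane-4β,6β-diol; 20 3,4-dimethoxybenzoyl chloride
Product: 21 (1S,2S,4S,5R,6S,8R,9S)-2-acetoxy-8,9-epoxy-4-hydroxy-4-isopropyl-1,8-dimethylbicyclo[5.3.0]dec-6-yl 3,4-dimethoxybenzoate (CNP0330776.1)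
Conditions: Et3N, DMAP, CH2Cl2, 0 °C to rt
Reagents that add atoms: none
Why: DMAP-catalysed acylation of the one remaining secondary alcohol with the acid chloride. The tertiary C4 hydroxyl should not react, and the basic medium should leave the epoxide and the acetate untouched.

## Compound list

1 | 2,5-dimethylanisole | COc1cc(C)ccc1C | starting material
2 | 1-methoxy-2,5-dimethylcyclohexa-1,4-diene | COC1=C(C)CC=C(C)C1 | intermediate
3 | bromoform | BrC(Br)Br | starting material
4 | 7,7-dibromo-1-methoxy-3,6-dimethylbicyclo[4.1.0]hept-3-ene (racemic, cis-fused) | COC12CC(C)=CCC1(C)C2(Br)Br | intermediate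
5 | 2-bromo-3,6-dimethylcyclohepta-2,5-dien-1-one | O=C1C(Br)=C(C)CC=C(C)C1 | intermediate
6 | ethynyltrimethylsilane | C#C[Si](C)(C)C | starting material
7 | tributyltin hydride | CCCC[SnH](CCCC)CCCC | starting material
8 | (E)-trimethyl[2-(tributylstannyl)ethenyl]silane | C[Si](C)(C)/C=C/[Sn](CCCC)(CCCC)CCCC | intermediate
9 | 3,6-dimethyl-2-[(2E)-3-(trimethylsilyl)prop-2-enoyl]cyclohepta-2,5-dien-1-one | C[Si](C)(C)/C=C/C(=O)C1=C(C)CC=C(C)CC1=O | intermediate
10 | (3aR)-8-hydroxy-3a,6-dimethyl-4,7-dihydroazulen-1(3aH)-one | OC1=C2C(=O)C=C[C@@]2(C)CC=C(C)C1 | intermediate
11 | (3aR,8S,8aR)-8-hydroxy-3a,6-dimethyl-4,7,8,8a-tetrahydroazulen-1(3aH)-one | O[C@H]1CC(C)=CC[C@]2(C)C=CC(=O)[C@@H]12 | intermediate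
12 | 6β-(tert-butyldimethylsilyloxy)-1β,8-dimethyl-5αH-bicyclo[5.3.0]deca-2,8-dien-4-one | CC(C)(C)[Si](C)(C)O[C@H]1CC(C)=CC[C@]2(C)C=CC(=O)[C@@H]12 | intermediate
13 | 6β-(tert-butyldimethylsilyloxy)-4α-isopropyl-1β,8-dimethyl-5αH-bicyclo[5.3.0]deca-2,8-dien-4β-ol | CC(C)(C)[Si](C)(C)O[C@H]1CC(C)=CC[C@]2(C)C=C[C@](O)(C(C)C)[C@@H]12 | intermediate
14 | 4β-(dimethylsilyloxy) ether of 13 | CC(C)(C)[Si](C)(C)O[C@H]1CC(C)=CC[C@]2(C)C=C[C@](O[SiH](C)C)(C(C)C)[C@@H]12 | intermediate (not isolated)
15 | bridged siloxane: 2β-Si, 4β-O joined by SiMe2 | CC(C)(C)[Si](C)(C)O[C@H]1CC(C)=CC[C@]2(C)[C@@H]3C[C@](O[Si]3(C)C)(C(C)C)[C@@H]12 | intermediate (not isolated)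
16 | 6β-(tert-butyldimethylsilyloxy)-4α-isopropyl-1β,8-dimethyl-5αH-bicyclo[5.3.0]dec-8-ene-2β,4β-diol | CC(C)(C)[Si](C)(C)O[C@H]1CC(C)=CC[C@]2(C)[C@@H](O)C[C@](O)(C(C)C)[C@@H]12 | intermediate
17 | 2β-acetoxy-6β-(tert-butyldimethylsilyloxy)-4α-isopropyl-1β,8-dimethyl-5αH-bicyclo[5.3.0]dec-8-en-4β-ol | CC(C)(C)[Si](C)(C)O[C@H]1CC(C)=CC[C@]2(C)[C@@H](OC(C)=O)C[C@](O)(C(C)C)[C@@H]12 | intermediate
18 | 2β-acetoxy-4α-isopropyl-1β,8-dimethyl-5αH-bicyclo[5.3.0]dec-8-ene-4β,6β-diol | O[C@H]1CC(C)=CC[C@]2(C)[C@@H](OC(C)=O)C[C@](O)(C(C)C)[C@@H]12 | intermediate
19 | 2β-acetoxy-8β,9β-epoxy-4α-isopropyl-1β,8α-dimethyl-5αH-bicyclo[5.3.0]decane-4β,6β-diol | O[C@H]1C[C@@]2(C)O[C@H]2C[C@]2(C)[C@@H](OC(C)=O)C[C@](O)(C(C)C)[C@@H]12 | intermediate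
20 | 3,4-dimethoxybenzoyl chloride | COc1ccc(C(Cl)=O)cc1OC | starting material
21 | CNP0330776.1, (1S,2S,4S,5R,6S,8R,9S)-2-acetoxy-8,9-epoxy-4-hydroxy-4-isopropyl-1,8-dimethylbicyclo[5.3.0]dec-6-yl 3,4-dimethoxybenzoate | COc1ccc(C(=O)O[C@H]2C[C@@]3(C)O[C@H]3C[C@]3(C)[C@@H](OC(C)=O)C[C@](O)(C(C)C)[C@@H]23)cc1OC | target

## Step count and risks

Total: 14 steps (13 in the main line plus the one-step preparation of stannane 8). Longest linear sequence: 13 steps (1 to 21 through steps 1–3 and 5–14).

**Step 6 (key step).** The ligand may fail to discriminate the two senses of conrotation at a fully substituted terminus. The Lewis acid may instead promote γ-deprotonation at C10 or C7, moving the ring alkenes into conjugation. The chelating product may hold the copper and stop turnover. Fallback: from 9, cyclisation with an achiral Lewis acid (Sc(OTf)3, CH2Cl2, (CF3)2CHOH) should give the racemic enol-enone F1. F1 is then submitted to the step-7 catalyst and stopped near half conversion, so that the reduction acts as a kinetic resolution: only the (R)-enantiomer offers the pairing in which the catalyst and the angular methyl both favour α-attack at C6. This moves the enantio-determining event from the electrocyclisation to the hydride transfer and returns to the route at 11.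

**Step 7.** Hydride may go to the wrong carbonyl or to both, the ketol may dehydrate to the cross-conjugated dienone under the amine/acid medium, or the reduction may pass through the cis-fused tautomer. Fallback: from 10, reduction with a ketoreductase (NADPH, glucose dehydrogenase recycling, aqueous buffer with co-solvent) chosen from a panel for the 6S, 5αH ketol. Enzymatic dynamic kinetic reduction of 2-substituted 1,3-diketones is established, works at neutral pH where dehydration is slow, and does not depend on a facial model. It returns to the route at 11 without a new intermediate.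

**Step 10.** The bridged hydrosilylation forces silicon onto C2 cis to the angular methyl. Ring strain and crowding may make it slower than intermolecular hydrosilylation or platinum-hydride alkene migration, and oxidation of the hindered C–Si bond may be sluggish. Fallback (C2 oxygen by conjugate addition, then inversion through the ketone): from 12, copper-catalysed conjugate borylation (CuCl, NaOt-Bu, Xantphos, B2pin2, MeOH, THF) should give the 2α-boryl ketone F2 by attack anti to the methyl. F2 is oxidised in the same flask (NaBO3·4H2O) to the 2α-hydroxy ketone F3. Excess i-PrMgCl/CeCl3 gives the 2α,4β-diol F4. Dess–Martin oxidation of the secondary alcohol (NaHCO3 buffer) gives the 2-ketone F5. NaBH4 (MeOH, −20 °C) attacks F5 anti to the neighbouring angular methyl and gives the 2β-alcohol, returning to the route at 16.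

**Step 5.** Direct coupling without CO insertion, palladium-hydride migration of the skipped diene, and polymerisation or γ-isomerisation of the doubly activated product may compete. Fallback (CO introduced first, then a CO-free acylation): from 5, palladium-catalysed hydroxycarbonylation (Pd(OAc)2, dppf, CO, H2O, Et3N, DMF) gives 2,5-dimethyl-7-oxocyclohepta-1,4-diene-1-carboxylic acid F6. Oxalyl chloride with catalytic DMF converts it into the acid chloride F7. Stille acylation of stannane 8 with F7 (PdCl2(PPh3)2, toluene, 60 °C) returns to the route at 9.

**Step 13.** Direction from a homoallylic hydroxyl is weaker than from an allylic one. The syn-1,3-diol may bind vanadium as a chelate and slow delivery, undirected attack would favour the α-face, and the C6 alcohol may be oxidised. Fallback: from 18, reagent-controlled Shi epoxidation (fructose-derived ketone catalyst, Oxone, buffered MeCN/dimethoxymethane/H2O, 0 °C), using the enantiomer of the ketone that delivers oxygen to the β-face of the trisubstituted alkene. Facial selection then comes from the catalyst instead of the substrate. It returns to the route at 19 without a new intermediate.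

## Further compounds

F1 | step 6 | racemic 8-hydroxy-3a,6-dimethyl-4,7-dihydroazulen-1(3aH)-one | OC1=C2C(=O)C=CC2(C)CC=C(C)C1
F0 | step 7 | none | none
F2 | step 10 | 6β-(tert-butyldimethylsilyloxy)-1β,8-dimethyl-2α-(pinacolboryl)-5αH-bicyclo[5.3.0]dec-8-en-4-one | CC(C)(C)[Si](C)(C)O[C@H]1CC(C)=CC[C@]2(C)[C@H](B3OC(C)(C)C(C)(C)O3)CC(=O)[C@@H]12
F3 | step 10 | 6β-(tert-butyldimethylsilyloxy)-2α-hydroxy-1β,8-dimethyl-5αH-bicyclo[5.3.0]dec-8-en-4-one | CC(C)(C)[Si](C)(C)O[C@H]1CC(C)=CC[C@]2(C)[C@H](O)CC(=O)[C@@H]12
F4 | step 10 | 6β-(tert-butyldimethylsilyloxy)-4α-isopropyl-1β,8-dimethyl-5αH-bicyclo[5.3.0]dec-8-ene-2α,4β-diol | CC(C)(C)[Si](C)(C)O[C@H]1CC(C)=CC[C@]2(C)[C@H](O)C[C@](O)(C(C)C)[C@@H]12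
F5 | step 10 | 6β-(tert-butyldimethylsilyloxy)-4β-hydroxy-4α-isopropyl-1β,8-dimethyl-5αH-bicyclo[5.3.0]dec-8-en-2-one | CC(C)(C)[Si](C)(C)O[C@H]1CC(C)=CC[C@]2(C)C(=O)C[C@](O)(C(C)C)[C@@H]12
F6 | step 5 | 2,5-dimethyl-7-oxocyclohepta-1,4-diene-1-carboxylic acid | OC(=O)C1=C(C)CC=C(C)CC1=O
F7 | step 5 | 2,5-dimethyl-7-oxocyclohepta-1,4-diene-1-carbonyl chloride | ClC(=O)C1=C(C)CC=C(C)CC1=O
F0 | step 13 | none | none
A1 | alternative 1 | cyclopentane diketone: C6 methyl ketone on C5, 2-oxobutyl arm on C1, 2β-OTBS, 4β-OMOM, 4α-isopropyl | CCC(=O)C[C@]1(C)[C@@H](O[Si](C)(C)C(C)(C)C)C[C@](OCOC)(C(C)C)[C@H]1C(C)=O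
A2 | alternative 1 | trans-fused bicyclic C6,C9-diketone with C8 methyl | O=C1C[C@H](C)C(=O)C[C@]2(C)[C@@H](O[Si](C)(C)C(C)(C)C)C[C@](OCOC)(C(C)C)[C@@H]12
A3 | alternative 2 | 2-diazo-5-(2-methoxy-4-methylphenyl)-6-methyl-5-(triethylsilyloxy)heptan-3-one | CC(C)[C@@](O[Si](CC)(CC)CC)(CC(=O)C(C)=[N+]=[N-])c1ccc(C)cc1OC
A4 | alternative 2 | bicyclic cycloheptatriene C2 ketone with quaternary C1 and C6 enol ether | CC(C)[C@@]1(O[Si](CC)(CC)CC)CC(=O)[C@@]2(C)C=CC(C)=CC(OC)=C12
A5 | alternative 3 | 2-diazocyclohexanone of the p-menthane series with C1 allylsilane arm, 2-OTBS and 4-OMOM | O=C1C(=[N+]=[N-])[C@](C)(C[C@H]([Si](C)(C)C)C(C)=C)[C@@H](O[Si](C)(C)C(C)(C)C)C[C@]1(OCOC)C(C)C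
A6 | alternative 3 | cyclopentane C6 methyl ester with all five ring stereocentres | COC(=O)[C@@H]1[C@@](OCOC)(C(C)C)C[C@H](O[Si](C)(C)C(C)(C)C)[C@@]1(C)C[C@H]([Si](C)(C)C)C(C)=C
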